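C1 (quaternary, CH3), C2, C3, C4 (isopropyl carbinol), C5 (ring-fusion CH), C6 (angelate), C7 (CH2), C8/C9 (epoxide, CH3 on C8), C10 (carbinol). The five-membered ring is C1–C5 and the seven-membered ring is C1, C5–C10. β is the face of the C1 methyl group, α the other face.
Cuts: the epoxide oxygen comes off C8/C9 and the angeloyl group off O-6. The C6 carbinol goes back to the ketone and then to its methyl enol ether C5=C6. Last, the ring bonds C1–C10 and C6–C7 are cut.
Enabling feature: C7 is the only CH2 of the seven-membered ring and lies between oxygenated C6 and olefinic C8. C5=C6–C7–C8=C9 is therefore a skipped diene facing the C1–C10 bond, which is what a cis-divinylcyclopropane (C6–C7–C8) leaves after a Cope shift. The oxygen on C6 marks that carbon as an alkoxycarbene carbon.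
Forward: the five-membered ring is bought as 3-methylcyclopentenone and carried to a chromium carbene (C6). C7–C10 come from 3-methylbut-2-enal. The seven-membered ring closes when the two are heated together, and six functional-group steps finish the synthesis.
Stereochemistry: C4 comes from a resolution, C1 from C4 (face of the cyclopentene), and C10 from the E enol ether through the boat. C5 is set by α-face protonation, C6 by hydride delivered from the C4 hydroxyl, and C8/C9 by epoxidation directed by the C10 hydroxyl. The Z ester comes from angelic acid.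

Key step: step 7

Assumption: the enantiomer of the bromo carbinol kept in step 3 is identified as R by anomalous-dispersion X-ray analysis (bromine) before it is carried on. Locants in the names of bicyclic compounds are the perimeter locants defined above.

Step 1
Reactants: 1 3-methylcyclopent-2-en-1-one
Product: 3 2-bromo-3-methylcyclopent-2-en-1-one, via 2,3-dibromo-3-methylcyclopentanone 2 (not isolated)
Conditions: Br2, CH2Cl2, 0 °C; then Et3N, 0 °C → rt
Reagents that add atoms: bromine, BrBr
Why: Bromination–dehydrobromination, in which bromine adds across the enone and the amine removes the acidic C–H next to the carbonyl with E1cB loss of the tertiary bromide, is the standard entry to 2-bromocycloalkenones and leaves no stereocentre.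

Step 2
Reactants: 3 2-bromo-3-methylcyclopent-2-en-1-one; 4 isopropylmagnesium chloride
Product: 5 rac-2-bromo-3-methyl-1-(propan-2-yl)cyclopent-2-en-1-ol
Conditions: LaCl3·2LiCl (1 equiv), THF, 0 °C
Reagents that add atoms: none
Why: In this lanthanide-promoted Grignard 1,2-addition the oxophilic LaCl3·2LiCl activates the carbonyl so that addition should outrun β-hydride reduction and enolisation through the γ-methyl group; C4 is formed racemic.

Step 3
Reactants: 5 rac-2-bromo-3-methyl-1-(propan-2-yl)cyclopent-2-en-1-ol
Product: 6 (R)-2-bromo-3-methyl-1-(propan-2-yl)cyclopent-2-en-1-ol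
Conditions: preparative SFC, amylose tris(3,5-dimethylphenylcarbamate) on silica, CO2–i-PrOH, 35 °C
Reagents that add atoms: none
Why: Chromatographic resolution on a polysaccharide carbamate phase separates small polar alcohols without derivatising the hindered, acid-sensitive tertiary allylic carbinol, and it is the only source of absolute configuration (C4 = R).

Step 4
Reactants: 6 (R)-2-bromo-3-methyl-1-(propan-2-yl)cyclopent-2-en-1-ol
Product: 7 (R)-[2-bromo-3-methyl-1-(propan-2-yl)cyclopent-2-en-1-yl]oxy(triethyl)silane
Conditions: Et3SiOTf, 2,6-lutidine, CH2Cl2, 0 °C → rt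
Reagents that add atoms: triethylsilyl trifluoromethanesulfonate, CC[Si](CC)(CC)OS(=O)(=O)C(F)(F)F
Why: O-silylation with a silyl triflate and a hindered pyridine base is the usual method for tertiary alcohols, runs under non-ionising conditions and does not touch C4.

Step 5
Reactants: 7 (R)-[2-bromo-3-methyl-1-(propan-2-yl)cyclopent-2-en-1-yl]oxy(triethyl)silane; 8 chromium hexacarbonyl
Product: 11 pentacarbonyl{methoxy[(5R)-2-methyl-5-(propan-2-yl)-5-(triethylsilyloxy)cyclopent-1-en-1-yl]carbene}chromium, via vinyllithium 9 (not isolated), via lithium acylchromate 10 (not isolated)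
Conditions: t-BuLi (2 equiv), Et2O, −78 °C; cannula into Cr(CO)6, Et2O, 0 °C → rt; evaporate; Me3OBF4, CH2Cl2, 0 °C → rt
Reagents that add atoms: trimethyloxonium tetrafluoroborate, C[O+](C)C.F[B-](F)(F)F; tert-butyllithium, [Li]C(C)(C)C (its lithium stays only in 9 and 10)
Why: In this Fischer carbene synthesis bromine–lithium exchange gives 9, which adds to an exposed CO ligand of 8, and acylate 10 is O-methylated by the oxonium salt; keeping 9 at −78 °C until the transfer should stop an O-to-C silyl shift (retro-Brook) from competing.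

Step 6
Reactants: 12 3-methylbut-2-enal
Product: 13 (E)-tert-butyl(dimethyl)[(3-methylbuta-1,3-dien-1-yl)oxy]silane
Conditions: t-BuMe2SiOTf, Et3N, Et2O, 0 °C → rt; distillation
Reagents that add atoms: tert-butyldimethylsilyl trifluoromethanesulfonate, CC(C)(C)[Si](C)(C)OS(=O)(=O)C(F)(F)F
Why: In this vinylogous soft enolisation O-silylation gives the s-trans oxocarbenium ion, from which the amine removes a γ-methyl proton, so the E dienol ether should dominate and can be freed from any Z isomer by distillation.

Step 7
Reactants: 11 pentacarbonyl{methoxy[(5R)-2-methyl-5-(propan-2-yl)-5-(triethylsilyloxy)cyclopent-1-en-1-yl]carbene}chromium; 13 (E)-tert-butyl(dimethyl)[(3-methylbuta-1,3-dien-1-yl)oxy]silane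
Product: 15 (1S,4R,10R)-6-methoxy-1,8-dimethyl-4-(propan-2-yl)-4-(triethylsilyloxy)-10-(tert-butyldimethylsilyloxy)hydroazulene-5,8-diene, via cis-divinylcyclopropane 14 (not isolated)
Conditions: 13 (3 equiv), toluene, CO (1 atm), 80 °C, then 110 °C
Reagents that add atoms: none
Why: This is the known formal (4+3) annulation of alkenyl(alkoxy) Fischer carbene complexes with electron-rich 1,3-dienes: C7, the diene terminus with the largest HOMO coefficient, attacks the electrophilic carbene carbon C6, the C6–Cr bond collapses onto C8 with release of Cr(CO)5 (taken up by CO as Cr(CO)6), and cis-divinylcyclopropane 14 then undergoes a strain-driven Cope rearrangement. The transient three-membered ring C6–C7–C8 closes by this stepwise (2+1) carbene transfer, and the seven-membered ring closes pericyclically by a suprafacial [3,3] shift through the endo-boat array, in which C6–C8 breaks, C1–C10 forms and the olefins move to C5=C6 and C8=C9. C10 is controlled by the E geometry of 13, because in the boat the two outward substituents (C2 on C1, the silyloxy group on C10) finish cis, which puts O-10 on the α face, trans to the C1 methyl group. C1 is controlled by C4: the SiEt3 group lies anti to the isopropyl group and so over the β face of the cyclopentene, while the isopropyl group turns only its methine hydrogen over the α face, so the C8–C9=C10 arm with its bulky silyloxy group should bond to C1 from the α face and leave the two silyloxy groups on opposite faces. The step needs attack at C7=C8 and not at the enol ether bond C9=C10, cyclopropanation and not Diels–Alder addition or metathesis, and a cis pair of alkenyl groups; the vinylogous donor polarisation of 13 secures the first, the fully substituted, twisted C1=C5 bond (no dienophile) together with the CO atmosphere secures the second, and the weak, doubly allylic, methoxy-substituted C6–C8 bond, which lets a trans isomer stereomutate below the rearrangement temperature, secures the third. The second heating stage is needed because the C1 methyl group is the inward substituent of the boat.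

Step 8
Reactants: 15 (1S,4R,10R)-6-methoxy-1,8-dimethyl-4-(propan-2-yl)-4-(triethylsilyloxy)-10-(tert-butyldimethylsilyloxy)hydroazulene-5,8-diene
Product: 16 (1S,4R,5R,10R)-1,8-dimethyl-4-(propan-2-yl)-4-(triethylsilyloxy)-10-(tert-butyldimethylsilyloxy)hydroazul-8-en-6-one (trans-fused, H-5 α)
Conditions: oxalic acid (0.1 M aq.), THF, 0 °C → rt
Reagents that add atoms: water, O
Why: In this enol ether hydrolysis by rate-limiting C-protonation a weak carboxylic acid acts as general acid on the electron-rich C5=C6 bond but is too weak to protonate the poorly basic silyl ether oxygen, which should hold back Stork–Danheiser-type loss of the C4 oxygen; the proton should reach C5 on the α face, away from the C1 methyl and SiEt3 groups, giving the trans-fused ketone that is also the more stable epimer (C6 anti to the isopropyl group), so no basic equilibration is needed that would endanger the β-silyloxy group and the skipped C8=C9 olefin.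

Step 9
Reactants: 16 (1S,4R,5R,10R)-1,8-dimethyl-4-(propan-2-yl)-4-(triethylsilyloxy)-10-(tert-butyldimethylsilyloxy)hydroazul-8-en-6-one
Product: 17 (1S,4R,5R,10R)-4-hydroxy-1,8-dimethyl-4-(propan-2-yl)-10-(tert-butyldimethylsilyloxy)hydroazul-8-en-6-one
Conditions: HF·pyridine, pyridine, THF, 0 °C → rt
Reagents that add atoms: none
Why: In this fluoride-driven desilylation the SiEt3 ether should be cleaved by buffered HF·pyridine well before the neopentyl secondary t-BuMe2Si ether at C10, and the weakly acidic medium avoids retro-aldol opening or dehydration of the β-hydroxy ketone.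

Step 10
Reactants: 17 (1S,4R,5R,10R)-4-hydroxy-1,8-dimethyl-4-(propan-2-yl)-10-(tert-butyldimethylsilyloxy)hydroazul-8-en-6-one
Product: 18 (1S,4R,5S,6S,10R)-1,8-dimethyl-4-(propan-2-yl)-10-(tert-butyldimethylsilyloxy)hydroazul-8-ene-4,6-diol (OH-4 β, OH-6 α)
Conditions: Me4NBH(OAc)3, MeCN–AcOH, −30 → 0 °C
Reagents that add atoms: none
Why: In this Evans–Saksena hydroxyl-directed reduction the C4 hydroxyl replaces an acetate on boron and the hydride is then delivered intramolecularly to the β face of C6=O, the face on which O-4 lies, so the new hydroxyl should stand α (6S, 1,3-anti to O-4), while the unbound reagent is too weak to reduce the ketone.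

Step 11
Reactants: 18 (1S,4R,5S,6S,10R)-1,8-dimethyl-4-(propan-2-yl)-10-(tert-butyldimethylsilyloxy)hydroazul-8-ene-4,6-diol; 19 angelic acid, (Z)-2-methylbut-2-enoic acid
Product: 21 (1S,4R,5S,6S,10R)-4-hydroxy-1,8-dimethyl-4-(propan-2-yl)-10-(tert-butyldimethylsilyloxy)hydroazul-8-en-6-yl (Z)-2-methylbut-2-enoate, via mixed anhydride 20 (not isolated)
Conditions: 19, 2,4,6-Cl3C6H2COCl, Et3N, toluene, rt; then 18, 80 °C
Reagents that add atoms: 2,4,6-trichlorobenzoyl chloride, O=C(Cl)c1c(Cl)cc(Cl)cc1Cl (its aroyl group stays only in 20)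
Why: In this Yamaguchi esterification run without a nucleophilic catalyst the hindered aroyl half of 20 directs the alcohol to the angeloyl carbonyl and the Z olefin should not isomerise to the tiglate; only the secondary C6 hydroxyl reacts, since O-4 is tertiary and O-10 is silylated.

Step 12
Reactants: 21 (1S,4R,5S,6S,10R)-4-hydroxy-1,8-dimethyl-4-(propan-2-yl)-10-(tert-butyldimethylsilyloxy)hydroazul-8-en-6-yl (Z)-2-methylbut-2-enoate
Product: 22 (1S,4R,5S,6S,10R)-4,10-dihydroxy-1,8-dimethyl-4-(propan-2-yl)hydroazul-8-en-6-yl (Z)-2-methylbut-2-enoate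
Conditions: Bu4NF, AcOH, THF, rt
Reagents that add atoms: none
Why: Fluoride desilylation buffered with acetic acid should free the C10 hydroxyl without ester cleavage, acyl shift or isomerisation of the angelate.

Step 13
Reactants: 22 (1S,4R,5S,6S,10R)-4,10-dihydroxy-1,8-dimethyl-4-(propan-2-yl)hydroazul-8-en-6-yl (Z)-2-methylbut-2-enoate
Product: 23 (1S,4R,5S,6S,8R,9S,10S)-8,9-epoxy-4,10-dihydroxy-1,8-dimethyl-4-(propan-2-yl)hydroazulan-6-yl (Z)-2-methylbut-2-enoate
Conditions: VO(acac)2 (cat.), t-BuOOH, CH2Cl2, 0 °C → rt
Reagents that add atoms: tert-butyl hydroperoxide, CC(C)(C)OO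
Why: In this hydroxyl-directed vanadium-catalysed epoxidation the C10 alkoxide binds the vanadium peroxide and oxygen is delivered to the same (α) face of C8=C9, the syn rule that holds for cyclic allylic alcohols up to seven-membered rings, which should set 8R,9S, while the electron-poor angelate olefin is not attacked.

Compound list
1 | 3-methylcyclopent-2-en-1-one | CC1=CC(=O)CC1 | starting material
2 | 2,3-dibromo-3-methylcyclopentan-1-one (trans, racemic) | CC1(Br)CCC(=O)C1Br | intermediate
3 | 2-bromo-3-methylcyclopent-2-en-1-one | CC1=C(Br)C(=O)CC1 | intermediate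
4 | isopropylmagnesium chloride | CC(C)[Mg]Cl | starting material
5 | rac-2-bromo-3-methyl-1-(propan-2-yl)cyclopent-2-en-1-ol | CC1=C(Br)C(O)(C(C)C)CC1 | intermediate
6 | (R)-2-bromo-3-methyl-1-(propan-2-yl)cyclopent-2-en-1-ol | BrC1=C(C)CC[C@@]1(O)C(C)C | intermediate
7 | (R)-[2-bromo-3-methyl-1-(propan-2-yl)cyclopent-2-en-1-yl]oxy(triethyl)silane | BrC1=C(C)CC[C@@]1(O[Si](CC)(CC)CC)C(C)C | intermediate
8 | chromium hexacarbonyl | O=C=[Cr](=C=O)(=C=O)(=C=O)(=C=O)=C=O | starting material
9 | [(5R)-2-methyl-5-(propan-2-yl)-5-(triethylsilyloxy)cyclopent-1-en-1-yl]lithium | [Li]C1=C(C)CC[C@@]1(O[Si](CC)(CC)CC)C(C)C | intermediate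
10 | lithium pentacarbonyl{[(5R)-2-methyl-5-(propan-2-yl)-5-(triethylsilyloxy)cyclopent-1-en-1-yl]oxidocarbene}chromate | [Li+].[O-]C(=[Cr](=C=O)(=C=O)(=C=O)(=C=O)=C=O)C1=C(C)CC[C@@]1(O[Si](CC)(CC)CC)C(C)C | intermediate
11 | pentacarbonyl{methoxy[(5R)-2-methyl-5-(propan-2-yl)-5-(triethylsilyloxy)cyclopent-1-en-1-yl]carbene}chromium | COC(=[Cr](=C=O)(=C=O)(=C=O)(=C=O)=C=O)C1=C(C)CC[C@@]1(O[Si](CC)(CC)CC)C(C)C | intermediate
12 | 3-methylbut-2-enal | CC(C)=CC=O | starting material
13 | (E)-tert-butyl(dimethyl)[(3-methylbuta-1,3-dien-1-yl)oxy]silane | C=C(C)/C=C/O[Si](C)(C)C(C)(C)C | intermediate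
14 | cis-divinylcyclopropane: C6 (S) carries OCH3 and the (5R)-cyclopentenyl group, C8 (R) carries CH3 and the (E)-2-(tert-butyldimethylsilyloxy)vinyl group, the two alkenyl groups cis | CO[C@@]1(C2=C(C)CC[C@@]2(O[Si](CC)(CC)CC)C(C)C)C[C@]1(C)/C=C/O[Si](C)(C)C(C)(C)C | intermediate
15 | (1S,4R,10R)-hydroazulene-5,8-diene: C5=C6 methyl enol ether, C8=C9 olefin, CH3-1 β, OSiEt3-4 β, isopropyl α, OSiMe2t-Bu-10 α | COC1CC(C)=C[C@@H](O[Si](C)(C)C(C)(C)C)[C@@]2(C)CC[C@@](O[Si](CC)(CC)CC)(C(C)C)C2=1 | intermediate
16 | (1S,4R,5R,10R)-C6 ketone, trans-fused (H-5 α), both silyl ethers in place | O=C1CC(C)=C[C@@H](O[Si](C)(C)C(C)(C)C)[C@@]2(C)CC[C@@](O[Si](CC)(CC)CC)(C(C)C)[C@H]12 | intermediate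
17 | (1S,4R,5R,10R)-4-hydroxy C6 ketone, C10 silyl ether | O=C1CC(C)=C[C@@H](O[Si](C)(C)C(C)(C)C)[C@@]2(C)CC[C@@](O)(C(C)C)[C@H]12 | intermediate
18 | (1S,4R,5S,6S,10R)-4,6-diol (OH-4 β, OH-6 α), C10 silyl ether | O[C@H]1CC(C)=C[C@@H](O[Si](C)(C)C(C)(C)C)[C@@]2(C)CC[C@@](O)(C(C)C)[C@H]12 | intermediate
19 | angelic acid, (Z)-2-methylbut-2-enoic acid | C/C=C(/C)C(=O)O | starting material
20 | (Z)-2-methylbut-2-enoic 2,4,6-trichlorobenzoic anhydride | C/C=C(/C)C(=O)OC(=O)c1c(Cl)cc(Cl)cc1Cl | intermediate
21 | (1S,4R,5S,6S,10R)-6-angelate, free OH-4, C10 silyl ether | C/C=C(/C)C(=O)O[C@H]1CC(C)=C[C@@H](O[Si](C)(C)C(C)(C)C)[C@@]2(C)CC[C@@](O)(C(C)C)[C@H]12 | intermediate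
22 | (1S,4R,5S,6S,10R)-6-angelate 4,10-diol, C8=C9 olefin | C/C=C(/C)C(=O)O[C@H]1CC(C)=C[C@@H](O)[C@@]2(C)CC[C@@](O)(C(C)C)[C@H]12 | intermediate
23 | (1S,4R,5S,6S,8R,9S,10S)-8,9-epoxy-4,10-dihydroxy-1,8-dimethyl-4-(propan-2-yl)hydroazulan-6-yl (Z)-2-methylbut-2-enoate | C/C=C(/C)C(=O)O[C@H]1C[C@@]2(C)O[C@H]2[C@@H](O)[C@@]2(C)CC[C@@](O)(C(C)C)[C@H]12 | target

Total step count: 13. Longest linear sequence: 12 (steps 1–5 and 7–13).

Steps most likely to fail

Step 7. The C4 centre lies far from the forming C1–C10 bond, so discrimination between the two faces of the cyclopentene may be weak. The carbene may also attack the C9=C10 enol ether bond, or decay before the crowded C6–C8 bond is made. The fallback moves stereocontrol from the substrate to an auxiliary on the carbene oxygen, next to the centres that the cyclopropanation creates. It sets out from acylate 10 (made from 7 as in step 5) and returns at 16. Instead of being methylated, 10 is O-acetylated with acetyl bromide (CH2Cl2, −40 °C) to the acetoxycarbene complex F1. F1 exchanges its acetate for menthol of the appropriate handedness to give the menthyloxycarbene complex F2. Heated with 13 under CO, F2 passes through the cis-divinylcyclopropane F3 to the menthyl enol ether F4. Hydrolysis of F4 with aqueous oxalic acid releases menthol and gives 16. Both antipodes of menthol are sold, so the pairing that reinforces C4 can be chosen.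

Step 8. Acid may trigger departure of the C4 silyloxy group through the vinylogous oxocarbenium ion, with loss of the C4 oxygen. The C8=C9 olefin may also drift into conjugation with the new ketone. The fallback replaces proton transfer by halogen transfer followed by a radical step, so no acid and no enolate are involved. It sets out from 15 and returns at 16. N-Bromosuccinimide in NaHCO3-buffered aqueous THF (−78 → −20 °C) brominates the enol ether at C5, and water captures the oxocarbenium ion. This gives the 5-bromo ketone F5, in which C4 is no longer allylic. Bu3SnH with AIBN (toluene, 80 °C) then replaces bromine by hydrogen, and the planar C5 radical should take up hydrogen on the open α face.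

Step 10. Ligand exchange at the hindered tertiary hydroxyl may be slow, so undirected hydride attack from the open α face could take over and invert the outcome at C6. The fallback uses that intrinsic preference. It sets out from 17 and returns at 21, so it also replaces step 11. LiBH(s-Bu)3 (THF, −78 °C) attacks the α face on purpose and gives the 6-epi diol F6 (OH-6 β). A Mitsunobu reaction of F6 with angelic acid 19 (PPh3, DIAD, toluene, 0 °C → rt) then installs the ester with inversion at C6.

Further compounds
F1 | step 7 | pentacarbonyl{acetoxy[(5R)-2-methyl-5-(propan-2-yl)-5-(triethylsilyloxy)cyclopent-1-en-1-yl]carbene}chromium | CC(=O)OC(=[Cr](=C=O)(=C=O)(=C=O)(=C=O)=C=O)C1=C(C)CC[C@@]1(O[Si](CC)(CC)CC)C(C)C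
F2 | step 7 | pentacarbonyl{(menthyloxy)[(5R)-2-methyl-5-(propan-2-yl)-5-(triethylsilyloxy)cyclopent-1-en-1-yl]carbene}chromium (menthyl stereochemistry not shown in F2–F4) | CC(C)C1CCC(C)CC1OC(=[Cr](=C=O)(=C=O)(=C=O)(=C=O)=C=O)C2=C(C)CC[C@@]2(O[Si](CC)(CC)CC)C(C)C
F3 | step 7 | menthyloxy analogue of cis-divinylcyclopropane 14 | CC(C)C3CCC(C)CC3O[C@@]1(C2=C(C)CC[C@@]2(O[Si](CC)(CC)CC)C(C)C)C[C@]1(C)/C=C/O[Si](C)(C)C(C)(C)C
F4 | step 7 | menthyl enol ether analogue of 15 | CC(C)C3CCC(C)CC3OC1CC(C)=C[C@@H](O[Si](C)(C)C(C)(C)C)[C@@]2(C)CC[C@@](O[Si](CC)(CC)CC)(C(C)C)C2=1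
F5 | step 8 | 5-bromo derivative of ketone 16 (bromine on the α face of C5) | O=C1CC(C)=C[C@@H](O[Si](C)(C)C(C)(C)C)[C@@]2(C)CC[C@@](O[Si](CC)(CC)CC)(C(C)C)[C@]12Br
F6 | step 10 | (1S,4R,5S,6R,10R)-4,6-diol, C6 epimer of 18 | O[C@@H]1CC(C)=C[C@@H](O[Si](C)(C)C(C)(C)C)[C@@]2(C)CC[C@@](O)(C(C)C)[C@H]12
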